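The readings were computed on assumed constants; the scatter is artificial.

The amounts came first. In the flask asked about, which is Saturday's run followed further, 0.50 mM of starting complex met 0.500 mM of incoming ligand at 20 °C; on Thursday twice that starting complex met the same ligand charge.

in all of them: temperature 20 °C
- Saturday's: starting complex 0.50 mM; incoming ligand 0.50 mM; protic impurity 0.010 mM; the very flask that is asked about, followed so far
- Thursday's: starting complex 1 mM; incoming ligand 0.50 mM; protic impurity 0.010 mM; run made earlier
- flask: starting complex 0.50 mM; incoming ligand 0.500 mM; protic impurity 0.0100 mM; time 40 min

| run | time / min | complex with one exchanged / % |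
|---|---|---|
| Saturday's | 2.00 | 64.2 |
| Saturday's | 3.00 | 63.7 |
| Saturday's | 5.00 | 64.0 |
| Saturday's | 8.00 | 63.5 |
| Saturday's | 15.0 | 63.7 |
| Saturday's | 25.0 | 64.4 |
| Thursday's | 0.417 | 42.2 |
| Thursday's | 0.667 | 44.7 |
| Thursday's | 1.33 | 44.7 |
| Thursday's | 2.00 | 45.3 |
| Thursday's | 3.00 | 45.5 |
| Thursday's | 6.00 | 45.8 |

(each reading ± 0.5 percentage points)

* complex with one exchanged, in percent of the starting complex first charged, at 40 min
* what to do for the largest gain in complex with one exchanged; "none" if nothing gains more than 2 percentage points (delta / epsilon / beta / zeta / none)
* complex with one exchanged present, in percent of the starting complex first charged, after epsilon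
* complex with one exchanged present, in percent of the starting complex first charged, after beta

- delta: at 40 min take out 90 % of the leaving ligand then present, then wait 80 min
- epsilon: change nothing and wait 80 min more
- beta: at 40 min raise the temperature by 15 K, then wait 80 min
- zeta: at 40 min add incoming ligand, 50.0 % of the amount charged, then wait 80 min

- the volume of additions can be left aside
- the earlier runs do not show what temperature does; that part of a forecast is a guess

The bench rule says one equivalent of ligand buys one exchange, so I reckoned with what was left and not with what was made. Saturday's readings lay flat around a mean of 63.9 %, so I took that value for 40 min and for epsilon. At 1.00 equivalents, this leaves 36.1 % as the unclaimed share, the part of the charged incoming ligand not found in complex with one exchanged. If one exchange were the whole story, that share would be free ligand, and the quotient c(leaving ligand)·c(one exchanged)/(c(starting complex)·c(incoming ligand)) would read 3.14.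

Thursday's ratio of ligand to complex, 0.500, marks the border of the rule. There the ligand was the limiting reagent, nearly all of it lay in complex with one exchanged, and the unclaimed share was 8.40 %. But its quotient read 9.21, larger than Saturday's, and one constant cannot be both. So I read the unclaimed share as a ceiling on free ligand, with part of it gone into a further exchange. Going from Thursday's ratio to Saturday's had raised the reading by 18 percentage points, but the unclaimed share had risen too, by 28 points, so I made no firm choice among the options, and heating stayed an open guess.

The forecast gave 63.9 % at 40 min, 63.9 % after epsilon and 63.5 % after beta, and chose zeta, saying “Adding ligand looks slightly better”.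

The flask gave 63.9 %, then 63.9 % after epsilon and 74.4 % after beta. Beta changed the reading by 11 points, delta by 0.058 points and zeta by −6.1 points, so the best choice was beta.

    starting complex + incoming ligand ⇌ leaving ligand + complex with one exchanged (K = 53.0, k = 690 /M/s, Ea = 38.0 kJ/mol, ΔH = −14.0 kJ/mol)
    complex with one exchanged + incoming ligand ⇌ leaving ligand + complex with two exchanged (K = 1.80, k = 270 /M/s, Ea = 44.0 kJ/mol, ΔH = −54.0 kJ/mol)
    complex with two exchanged + incoming ligand ⇌ leaving ligand + complex with three exchanged (K = 17.0, k = 540 /M/s, Ea = 37.0 kJ/mol, ΔH = −84.0 kJ/mol)
    protic impurity + starting complex → quenched substrate (k = 3200 /M/s, Ea = 26.0 kJ/mol)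
    (constants at 20 °C)

In the flask, the unclaimed share of 36.1 % held 5.3 % free ligand at 40.0 min, so 31 points of the charge sat in complex with two exchanged and complex with three exchanged. The neighbour charged with 0.30 mM of starting complex, at 1.67 equiv of ligand, read 52.7 %, which makes its unclaimed share 68.4 %. Free ligand there was 10.9 % of its charge, so 58 points had gone past the first exchange, more than in the flask, and complex with three exchanged stood at 24.2 % of the starting complex.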